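The readings were generated by integration for substances that don't exist; the scatter is artificial.

In a one-step world, starting material and reagent in the second phase give target and nothing else, so target climbs towards what the limiting reagent allows, 0.700 equiv, while its slope sinks gently.

| flask | starting material | reagent in the second phase | remark | time | volume of the second phase over the first |
|---|---|---|---|---|---|
| red | 0.80 M | 0.70 equiv | the very flask that is asked about, followed so far |  |  |
| flask | 0.80 M | 0.700 equiv |  | 1.0 h | 0.25 |

red run (percent of the starting material charged)

| time / min | target / % |
|---|---|
| 0.500 | 1.0 |
| 1.33 | 2.9 |
| 2.50 | 7.4 |
| 4.00 | 10.9 |
| 6.00 | 13.0 |
| 8.00 | 17.5 |

(readings scatter by 1 percentage point)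

* when, up to 1.0 h, the flask holds most target
* the amount of target, in percent of the starting material charged, at that time
* the first time at which target reaches 12%, in the same percent

- in the second phase: reagent in the second phase; everything else is in the first
- charges count per volume of the first phase; a concentration in a rate is the amount of a species over the volume of its own phase; every rate counts per litre of the first phase
- the earlier runs hold the two phases in the same ratio of volumes as the flask asked about

We read the red run, this same flask followed through its first minutes, as two rates. Up to 4.00 min, target gains 0.0272 /min of the charge; from there to 8.00 min it gains 0.0165 /min, which is less, a ratio of 0.607. This fall of the slope is what we carry forward. If we continue this fall in a straight line through the middles of the two stretches, the slope reaches zero at 0.202 h, the stop time. With a scatter of 1 percentage point on each reading, this is a rough time. We then put that first answer back in: from the reading at 4.00 min, a slope falling to zero by the stop time adds a triangle, so by our reckoning target tops out near 19.8%.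

The forecast differs from our reckoning: it gives 50% at 1 h, later than our stop time, and 12% at 0.082 h. It rests on a second-order law that fits, in its words, “with no sign of anything else needed”.

The flask holds most target, 17.0%, at 0.213 h, close to our rough stop time, and reaches 12% at 0.0740 h.

starting material + reagent in the reaction phase → target (k = 0.103 /M/min); reagent in the reaction phase + target → over-reacted product (k = 0.195 /M/min); reagent in the reaction phase ⇌ reagent in the second phase, rate k3*([reagent in the reaction phase] - [reagent in the second phase]/K3) per volume of the first phase (partition coefficient = 0.370, kL = 0.124 /min); starting material + target → side product (k = 0.0724 /M/min) The same flask read at 25 min, twice the stop time, has already passed its highest 17.0% and holds 14.9%. At 1.00 h the flask makes target at 0.343 of the rate at which it uses target up, each step taken net, and target stands at 8.78%.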